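## The problem

Pestaphilone D is a 7,8-dihydro-6H-isochromen-6-one: a pyran (ring A: O2, C1, C3, C4) fused along C4a–C8a to a cyclohexenone (ring B: C4a, C5, C6, C7, C8, C8a), with a seven-carbon chain (C9–C15) on C3. Its six stereocentres form two remote sets: C7 (tertiary carbinol with methyl) and C8 on ring B, and C9/C10 (trisubstituted epoxide), C13 and C14 on the chain. Neither set can steer the other, so each needs its own source of absolute configuration and the two halves are best joined late. On ring B the secondary carbinol C8 can be bought and should direct the quaternary centre C7 (7-OH trans to 8-OH). In the chain C14 can direct C13, whereas the epoxide needs reagent control on an E-trisubstituted alkene that sits next to the E-C11=C12 alkene. The core is a doubly vinylogous ester and is fragile in four ways: C1 accepts nucleophiles, the C9 epoxide on the enol-ether carbon C3 ionises with acid or π-acidic metals, the C6/C7 α-ketol can shift under base, and any carbanion at C8a next to a C4a carbonyl can expel the C8 oxygen. The enabling feature is the 1,2-relationship of the C6 ketone and the C7 carbinol, an acyloin. Both carbons are natural acceptors, so a C6 aldehyde turned into an acyl-anion equivalent can add to a C7 methyl ketone, which forges C6–C7, closes the non-aromatic ring B and creates C7 beside C8.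

## Retrosynthesis

Target 34 is first traced to its 8,14-bis(silyl) ether 33. Only two O–Si bonds are cut. The free secondary hydroxyls would complicate the metal-mediated union, and the tertiary C7 hydroxyl can stay free, so the last step is asked only to remove two silyl groups under near-neutral conditions.

In 33 the pyran is cut at C4–C4a and O2–C3, giving the ring B vinyl triflate 19 (C4a–OTf, hydroxymethylene C1 on C8a) and the terminal alkynyl epoxide 31. The neighbouring cuts are worse: C3–C9 would need an epoxide-bearing nucleophile, and O2–C1/C4–C4a would need an α,β-epoxy ketone. The chosen cut divides the molecule into halves of similar size that each carry one stereochemical set, and it forms an sp–sp2 bond at room temperature with the epoxide already in place. The forward step needs cross-coupling at C4a and then 6-endo addition of the C1 enol oxygen to C3.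

Triflate 19 is traced through the methoxymethylene dione 17 to dione 14 by cutting C8a–C1 and exchanging the C4a–O sulfonate for a carbonyl. C1 is added as a one-carbon electrophile to C8a, the terminal carbon of the only bis-silyl dienol ether that 14 can form, since C7 carries no hydrogen. This placement is preferred to a strong-base formylation because it never generates a free carbanion beside the C8 oxygen. The forward sequence needs γ-selectivity (C8a over C5) and sulfonylation of the C4a rather than the C6 oxygen.

Dione 14 comes from ketal 13 by hydrolysis. Ketol 13 is cut at C6–C7, the key disconnection, to the acyclic keto aldehyde 12. Cutting C7–C8 or C5–C6 instead would give aldol-type precursors whose tertiary carbinol stereocentre must be made beforehand. The C6–C7 cut leaves a chain with a single stereocentre (C8) and makes the quaternary centre in the ring-closing step. The forward reaction needs an acyl anion at C6, crossed chemoselectivity, and attack on the ketone face that puts the new hydroxyl trans to the C8 silyl ether. The C4a ketal masks the future enone carbon.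

Keto aldehyde 12 is traced through diol 11, ketone 10 and hydroxy ketone 9 to the ketal 8. It is then traced through β-keto ester 6 and dioxolanone acid 3 to (R)-malic acid 1, with 2,2-dimethoxypropane 2, mono-tert-butyl malonate 4 and 1,2-bis(trimethylsilyloxy)ethane 7 as the other building blocks. The cuts are C7–CH3, C4a–C5 and the ketal C–O bonds. Malic acid supplies C7, C8, C8a and C4a with C8 already R, and its acetonide differentiates the two carboxyls. The tert-butyl ester must survive the methyl addition, so the C6 aldehyde and C7 ketone are finally revealed together from diol 11.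

Alkyne 31 is traced to epoxy aldehyde 30 (one-carbon homologation, C3≡C4) and then to epoxy alcohol 29 and dienol 28 (C9–O and C10–O). An allylic alcohol is the one precursor for which the epoxide face is set by reagent and the C9=C10 alkene is selected over C11=C12. C9 is quaternary, so aldehyde 30 cannot epimerise.

Dienol 28 is cut at C9=C10 and C11=C12 to dienoate 27, enal 25 and aldehyde 23, using the two stabilised ylides 26 and 24. Aldehyde 23 is traced through esters 22 and 21 to methyl (S)-3-hydroxybutanoate 20 by cutting the C13–CH3 bond. Both alkenes must form E, and C14 must direct the methylation at C13 anti.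

## Roads not taken

Alternative 1: Ring B is cut at C7–C8 and C4a–C8a. Forward, the silyloxyfuran A2 would add across its 2- and 5-positions to the (Z)-benzoyloxyacryloyl imide A3 to give the 7-oxanorbornene A1, with an oxygen bridge between C7 and C4a. In one step this forms two ring bonds and installs C1 (imide carbonyl on C8a), the C8 oxygen and the C6 enol ether. Step for step it is more convergent than the chosen plan, which spends steps 10 and 11 putting C1 on C8a. Its weak points are that regiochemistry, endo selectivity and absolute configuration all rest on one cycloaddition of a reversible furan diene, which would need a chiral Lewis acid. C4 arrives as an unactivated methyl on C4a, and joining it to the chain would mean acylation with an α,β-epoxy acyl unit, the most fragile possible form of the side chain. The chosen plan sets against this a C8 centre from the chiral pool and a side chain attached as an alkyne under mild coupling conditions.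

Alternative 2: The pyran is cut at C4–C4a and O2–C3, as in the chosen plan, but the forward step is an anodic ruthenium-catalysed C–H/O–H annulation. The hydroxymethylene dienone A5 and the alkyne A6 would give the tris-silyl ether A4 directly. This would save the triflation and needs no leaving group at C4a, which is a real advantage in step count and atom economy. The weak points are specific to this target. A6 is a terminal alkyne, the class that tends to form acetylides or dimerise under C–H annulation conditions. Its internal carbon carries a quaternary epoxide, which is hindered for O–C3 bond formation and labile under heated oxidative conditions. A5 still needs C1 on C8a, so the formylation problem remains. The chosen plan uses a two-electron coupling at room temperature that is routine for terminal alkynes.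

Alternative 3: Ring B is cut at C8–C8a. Forward, the glutaconate-type enolate of aldehyde A8 would add to its C8 aldehyde and give the aldol A7, which already carries C1 (ester on C8a) and C4 (methyl on C4a). This is shorter to a ring B bearing C1 than the chosen plan. Its weak points are that the quaternary carbinol C7 must be made enantiopure before the ring exists, which is harder than buying C8, and that the α/γ regiochemistry of the enolate must be controlled. C8 would then rest on Felkin control from a fully substituted neighbour. The ester must later be lowered to the aldehyde level beside an enone, and the C4 methyl leaves the same chain-attachment problem as Alternative 1. The chosen plan makes C7 in the ring-closing event under the control of C8 and the catalyst.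

Key step: step 8

Assumption: the (5aS,10bR) antipode of the aminoindanol-derived triazolium salt is taken as the one that reinforces the substrate bias in step 8; if the pairing proves mismatched, the (5aR,10bS) antipode is used with no other change.

Assumption: diones 14 and 17 and the hydroxymethylene compounds 19 and 32 are written as single tautomers, and the geometry of the exocyclic C8a=C1 bond in 17, 18, 19 and 32 is left open because it is lost on ring closure.

## Route

Step 1
Reactants: 1 (R)-malic acid; 2 2,2-dimethoxypropane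
Product: 3 2-[(4R)-2,2-dimethyl-5-oxo-1,3-dioxolan-4-yl]acetic acid
Conditions: TsOH·H2O (cat.), neat 2, rt
Reagents that add atoms: none
Why: Acid-catalysed transacetalisation forms the five-membered dioxolanone from the α-hydroxy acid only and leaves the β-carboxyl free; the stereocentre (future C8) is not touched.

Step 2
Reactants: 3 dioxolanone acid; 4 mono-tert-butyl malonate (3-tert-butoxy-3-oxopropanoic acid)
Product: 6 tert-butyl 4-[(4R)-2,2-dimethyl-5-oxo-1,3-dioxolan-4-yl]-3-oxobutanoate, via acyl imidazolide 5 (not isolated)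
Conditions: 1,1'-carbonyldiimidazole, THF, rt; then 4, MgCl2, Et3N, MeCN, rt; cold 0.5 M HCl
Reagents that add atoms: none
Why: Masamune–Brooks homologation: the magnesium malonate half-ester is C-acylated by the imidazolide and decarboxylates to the β-keto ester (C4a ketone, C5, C6). The tert-butyl ester is chosen so that it resists MeLi in step 4.

Step 3
Reactants: 6 β-keto ester; 7 1,2-bis(trimethylsilyloxy)ethane
Product: 8 tert-butyl 2-(2-{[(4R)-2,2-dimethyl-5-oxo-1,3-dioxolan-4-yl]methyl}-1,3-dioxolan-2-yl)acetate
Conditions: TMSOTf (5 mol%), CH2Cl2, −78 → −10 °C; pyridine quench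
Reagents that add atoms: none
Why: Noyori ketalisation under aprotic conditions converts the ketone into the dioxolane. No free glycol or protic acid is present, so the acyl-acetal ring and the tert-butyl ester should survive.

Step 4
Reactants: 8 ketal ester
Product: 9 tert-butyl 2-{2-[(2R)-2-hydroxy-3-oxobutyl]-1,3-dioxolan-2-yl}acetate
Conditions: MeLi (1.1 equiv), THF, −78 °C; aq. NH4Cl
Reagents that add atoms: methyllithium, [Li]C
Why: Mono-addition of an organolithium to an activated lactone (1,3-dioxolan-4-one): the tetrahedral lithium alkoxide persists at −78 °C and collapses on quench with loss of acetone to the α-hydroxy methyl ketone. The hindered tert-butyl ester is far less electrophilic and should stay intact.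

Step 5
Reactants: 9 hydroxy ketone
Product: 10 tert-butyl 2-{2-[(2R)-2-[(tert-butyldimethylsilyl)oxy]-3-oxobutyl]-1,3-dioxolan-2-yl}acetate
Conditions: TBSCl, imidazole, DMF, 0 °C → rt
Reagents that add atoms: tert-butyldimethylsilyl chloride, CC(C)(C)[Si](C)(C)Cl
Why: Standard silylation of a secondary alcohol. Imidazole is too weak a base to enolise the α-oxy ketone at a useful rate, so C8 should keep its configuration.

Step 6
Reactants: 10 silyloxy ketone ester
Product: 11 (3R)-3-[(tert-butyldimethylsilyl)oxy]-4-[2-(2-hydroxyethyl)-1,3-dioxolan-2-yl]butan-2-ol (both C2 epimers)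
Conditions: LiAlH4, Et2O, −20 → 0 °C; H2O, aq. NaOH
Reagents that add atoms: none
Why: Hydride reduction of the ketone and the ester together avoids the impossible task of reducing the ester selectively beside the ketone. The new carbinol centre is unimportant because it is oxidised again in step 7.

Step 7
Reactants: 11 diol
Product: 12 2-{2-[(2R)-2-[(tert-butyldimethylsilyl)oxy]-3-oxobutyl]-1,3-dioxolan-2-yl}acetaldehyde
Conditions: Dess–Martin periodinane (2.6 equiv), pyridine, CH2Cl2, 0 °C → rt
Reagents that add atoms: none
Why: Double Dess–Martin oxidation gives the C6 aldehyde and the C7 methyl ketone in one operation under buffered, non-enolising conditions, which protects the C8 centre and the β-ketal aldehyde.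

Step 8
Reactants: 12 keto aldehyde
Product: 13 (8S,9R)-9-[(tert-butyldimethylsilyl)oxy]-8-hydroxy-8-methyl-1,4-dioxaspiro[4.5]decan-7-one
Conditions: (5aS,10bR)-2-(pentafluorophenyl)-5a,10b-dihydro-4H,6H-indeno[2,1-b][1,2,4]triazolo[4,3-d][1,4]oxazin-2-ium tetrafluoroborate (15 mol%), Et3N (15 mol%), toluene (0.02 M), rt
Reagents that add atoms: none
Why: The triazolylidene freed by Et3N adds to the C6 aldehyde, and proton transfer gives the enaminol (Breslow intermediate), whose C6 is now nucleophilic. It adds to the C7 ketone, and loss of the carbene leaves the C6 ketone and the C7 tertiary alcohol. The closest known reaction type is the intramolecular crossed aldehyde–ketone benzoin cyclisation with aminoindanol-derived triazolium salts, which gives six-membered tertiary α-ketols. Ring B closes in a 6-exo-trig mode on the ketone carbonyl. C7 is controlled by C8 and by the catalyst: in a chair-like transition state the enaminol O–H is hydrogen-bonded to the ketone oxygen, which places the C7 oxygen pseudo-equatorial and the methyl pseudo-axial. The C8 silyloxy group sits equatorial and anti to the forming bond (polar Felkin–Anh), so the new hydroxyl should end up trans to it (7S in target numbering), and the chosen catalyst antipode is meant to reinforce this face. Crossed selectivity is secured because only the aldehyde can form the acyl anion and the α-silyloxy ketone is the only activated acceptor within reach. High dilution suppresses intermolecular homo-benzoin. The C4a ketal removes a competing carbonyl and favours the folded rotamer, and the weak amine base limits epimerisation at C8 and aldol pathways.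

Step 9
Reactants: 13 ketol ketal
Product: 14 (4S,5R)-5-[(tert-butyldimethylsilyl)oxy]-4-hydroxy-4-methylcyclohexane-1,3-dione
Conditions: PPTS, acetone–H2O (10:1), 50 °C
Reagents that add atoms: water, O
Why: Mild acid hydrolysis of the dioxolane is driven by formation of the enolised 1,3-dione. The secondary silyl ether tolerates pyridinium tosylate, and the enolised dione is not prone to β-elimination of the C8 oxygen.

Step 10
Reactants: 14 dione
Product: 17 (4S,5R)-5-[(tert-butyldimethylsilyl)oxy]-6-(methoxymethylidene)-4-methyl-4-[(trimethylsilyl)oxy]cyclohexane-1,3-dione, via tris-silyl dienol ether 15 (not isolated), via dimethyl acetal 16 (not isolated)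
Conditions: TMSOTf (4.5 equiv), i-Pr2NEt (6 equiv), CH2Cl2, −78 → 0 °C; then HC(OMe)3 (1.5 equiv), −78 → 0 °C; pH 7 phosphate buffer
Reagents that add atoms: trimethylsilyl triflate, C[Si](C)(C)OS(=O)(=O)C(F)(F)F; trimethyl orthoformate, COC(OC)OC
Why: Soft enolisation gives the only possible 1,3-bis(silyloxy)diene (C7 has no hydrogen) and silylates the C7 hydroxyl. Such dienes undergo Mukaiyama-type addition to orthoester-derived carbenium ions at the terminal carbon (here C8a), and the β-keto acetal then loses methanol under the same silyl triflate/amine conditions to the conjugated enol ether. No free carbanion forms at C8a, so the C8 silyl ether should not be expelled.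

Step 11
Reactants: 17 methoxymethylene dione
Product: 19 (4S,5R)-5-[(tert-butyldimethylsilyl)oxy]-4-hydroxy-6-(hydroxymethylidene)-4-methyl-3-oxocyclohex-1-en-1-yl trifluoromethanesulfonate, via methoxymethylene triflate 18 (not isolated)
Conditions: PhNTf2, Et3N, DMAP (cat.), CH2Cl2, 0 °C → rt; then 1 M HCl, THF, 0 °C
Reagents that add atoms: N-phenylbis(trifluoromethanesulfonimide), O=S(=O)(N(c1ccccc1)S(=O)(=O)C(F)(F)F)C(F)(F)F; water, O
Why: O-Sulfonylation of a cyclic 1,3-dione enolate should occur at the C4a oxygen, which is less hindered (the C6 oxygen is flanked by the quaternary C7) and more electron-rich (it is also the carbonyl of the methoxymethylene vinylogous ester). Dilute acid then hydrolyses the vinylogous ester to the hydroxymethylene group and removes the trimethylsilyl ether, before the acid-sensitive epoxide enters the sequence.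

Step 12
Reactants: 20 methyl (3S)-3-hydroxybutanoate
Product: 21 methyl (2S,3S)-3-hydroxy-2-methylbutanoate
Conditions: LiN(iPr)2 (2.2 equiv), THF, −78 → −20 °C; MeI, DMPU, −78 → 0 °C; aq. NH4Cl
Reagents that add atoms: iodomethane, CI
Why: Fráter–Seebach alkylation: the chelated lithium alkoxide–enolate dianion is methylated anti to the carbinol substituent, so C14 sets C13 (target numbering) and the anti 2S,3S isomer should result.

Step 13
Reactants: 21 anti hydroxy ester
Product: 22 methyl (2S,3S)-3-[(tert-butyldimethylsilyl)oxy]-2-methylbutanoate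
Conditions: TBSCl, imidazole, DMF, rt
Reagents that add atoms: tert-butyldimethylsilyl chloride, CC(C)(C)[Si](C)(C)Cl
Why: Standard silyl protection of the secondary alcohol; no stereocentre is affected.

Step 14
Reactants: 22 silyloxy ester
Product: 23 (2S,3S)-3-[(tert-butyldimethylsilyl)oxy]-2-methylbutanal
Conditions: i-Bu2AlH (1.1 equiv), CH2Cl2, −78 °C; aq. potassium sodium tartrate
Reagents that add atoms: none
Why: Partial reduction of an ester at low temperature. The aluminium hemiacetal is stable at −78 °C and releases the aldehyde on work-up; the aldehyde is used at once to avoid α-epimerisation.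

Step 15
Reactants: 23 aldehyde; 24 2-(triphenylphosphoranylidene)propanal
Product: 25 (2E,4R,5S)-5-[(tert-butyldimethylsilyl)oxy]-2,4-dimethylhex-2-enal
Conditions: toluene, 90 °C
Reagents that add atoms: none
Why: Wittig olefination with a stabilised formyl ylide gives the E-trisubstituted enal (C11=C12) directly. The weakly basic ylide should not epimerise the α-centre, and the α-substituted enal product is much less reactive towards a second olefination.

Step 16
Reactants: 25 enal; 26 ethyl 2-(triphenylphosphoranylidene)propanoate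
Product: 27 ethyl (2E,4E,6R,7S)-7-[(tert-butyldimethylsilyl)oxy]-2,4,6-trimethylocta-2,4-dienoate
Conditions: toluene, 80 °C
Reagents that add atoms: none
Why: A second Wittig olefination with a stabilised ylide is E-selective and sets the geometry of the alkene that becomes the C9–C10 epoxide.

Step 17
Reactants: 27 dienoate
Product: 28 (2E,4E,6R,7S)-7-[(tert-butyldimethylsilyl)oxy]-2,4,6-trimethylocta-2,4-dien-1-ol
Conditions: i-Bu2AlH (2.5 equiv), CH2Cl2, −78 °C; aq. potassium sodium tartrate
Reagents that add atoms: none
Why: 1,2-Reduction of a conjugated ester to the allylic alcohol, without touching the diene or the silyl ether.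

Step 18
Reactants: 28 dienol
Product: 29 {(2S,3S)-3-[(2E,4R,5S)-5-[(tert-butyldimethylsilyl)oxy]-4-methylhex-2-en-2-yl]-2-methyloxiran-2-yl}methanol
Conditions: Ti(OiPr)4 (10 mol%), L-(+)-diethyl tartrate (12 mol%), t-BuOOH, 4 Å molecular sieves, CH2Cl2, −20 °C
Reagents that add atoms: tert-butyl hydroperoxide, CC(C)(C)OO
Why: Katsuki–Sharpless asymmetric epoxidation: the allylic hydroxyl binds the titanium tartrate peroxide, so only the 2,3-alkene reacts. With L-(+)-tartrate this E-2-methyl allylic alcohol should give the (2S,3S)-epoxy alcohol, which corresponds to C9 and C10 of the target. The remote C13/C14 centres play no part (reagent control).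

Step 19
Reactants: 29 epoxy alcohol
Product: 30 (2R,3S)-3-[(2E,4R,5S)-5-[(tert-butyldimethylsilyl)oxy]-4-methylhex-2-en-2-yl]-2-methyloxirane-2-carbaldehyde
Conditions: Dess–Martin periodinane, pyridine, CH2Cl2, 0 °C → rt
Reagents that add atoms: none
Why: Buffered Dess–Martin oxidation of a primary alcohol. The epoxy aldehyde has a quaternary α-carbon and cannot epimerise.

Step 20
Reactants: 30 epoxy aldehyde
Product: 31 (2S,3S)-3-[(2E,4R,5S)-5-[(tert-butyldimethylsilyl)oxy]-4-methylhex-2-en-2-yl]-2-ethynyl-2-methyloxirane
Conditions: dimethyl (1-diazo-2-oxopropyl)phosphonate, K2CO3, MeOH, 0 °C → rt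
Reagents that add atoms: dimethyl (1-diazo-2-oxopropyl)phosphonate, COP(=O)(OC)C(=[N+]=[N-])C(C)=O
Why: Ohira–Bestmann (Seyferth–Gilbert) homologation turns the aldehyde into the terminal alkyne (future C3≡C4) under mild carbonate conditions that the trisubstituted epoxide and the silyl ether tolerate.

Step 21
Reactants: 19 hydroxymethylene triflate; 31 alkynyl epoxide
Product: 33 (7S,8R)-8-[(tert-butyldimethylsilyl)oxy]-3-{(2R,3S)-3-[(2E,4R,5S)-5-[(tert-butyldimethylsilyl)oxy]-4-methylhex-2-en-2-yl]-2-methyloxiran-2-yl}-7-hydroxy-7-methyl-7,8-dihydro-6H-isochromen-6-one, via hydroxymethylene enynone 32 (not isolated)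
Conditions: Pd(PPh3)4 (5 mol%), CuI (10 mol%), Et3N (3 equiv), DMF, rt; then 45 °C
Reagents that add atoms: none
Why: Sonogashira coupling of a vinylogous acyl triflate with a terminal alkyne (oxidative addition of zerovalent palladium at C4a, then copper acetylide transmetalation) forms C4–C4a. In the same pot, copper/amine-promoted 6-endo-dig addition of the hydroxymethylene oxygen to C3, the δ-terminus of the ynenone, closes ring A, as in tandem coupling–heteroannulations of β-halo unsaturated acids and enols. No stereocentre is touched.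

Step 22
Reactants: 33 bis-silyl ether
Product: 34 Pestaphilone D
Conditions: TBAF, AcOH (1:1), THF, 0 °C → rt
Reagents that add atoms: none
Why: Fluoride cleavage of the two secondary silyl ethers. Buffering with acetic acid keeps the medium near neutral, so that neither C1 (base, nucleophiles) nor the C9 epoxide (acid) should be attacked.

## Compound list

1 | (R)-malic acid, (2R)-2-hydroxybutanedioic acid | O[C@H](CC(=O)O)C(=O)O | starting material
2 | 2,2-dimethoxypropane | COC(C)(C)OC | starting material
3 | 2-[(4R)-2,2-dimethyl-5-oxo-1,3-dioxolan-4-yl]acetic acid | O=C(O)C[C@H]1OC(C)(C)OC1=O | intermediate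
4 | mono-tert-butyl malonate (3-tert-butoxy-3-oxopropanoic acid) | CC(C)(C)OC(=O)CC(=O)O | starting material
5 | (5R)-5-[2-(1H-imidazol-1-yl)-2-oxoethyl]-2,2-dimethyl-1,3-dioxolan-4-one (acyl imidazolide of 3) | O=C(C[C@H]1OC(C)(C)OC1=O)n1ccnc1 | intermediate
6 | tert-butyl 4-[(4R)-2,2-dimethyl-5-oxo-1,3-dioxolan-4-yl]-3-oxobutanoate | CC(C)(C)OC(=O)CC(=O)C[C@H]1OC(C)(C)OC1=O | intermediate
7 | 1,2-bis(trimethylsilyloxy)ethane | C[Si](C)(C)OCCO[Si](C)(C)C | starting material
8 | tert-butyl 2-(2-{[(4R)-2,2-dimethyl-5-oxo-1,3-dioxolan-4-yl]methyl}-1,3-dioxolan-2-yl)acetate | CC(C)(C)OC(=O)CC1(OCCO1)C[C@H]1OC(C)(C)OC1=O | intermediate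
9 | tert-butyl 2-{2-[(2R)-2-hydroxy-3-oxobutyl]-1,3-dioxolan-2-yl}acetate | CC(=O)[C@H](O)CC1(OCCO1)CC(=O)OC(C)(C)C | intermediate
10 | tert-butyl 2-{2-[(2R)-2-[(tert-butyldimethylsilyl)oxy]-3-oxobutyl]-1,3-dioxolan-2-yl}acetate | CC(=O)[C@H](O[Si](C)(C)C(C)(C)C)CC1(OCCO1)CC(=O)OC(C)(C)C | intermediate
11 | (3R)-3-[(tert-butyldimethylsilyl)oxy]-4-[2-(2-hydroxyethyl)-1,3-dioxolan-2-yl]butan-2-ol (both C2 epimers) | CC(O)[C@H](O[Si](C)(C)C(C)(C)C)CC1(OCCO1)CCO | intermediate
12 | 2-{2-[(2R)-2-[(tert-butyldimethylsilyl)oxy]-3-oxobutyl]-1,3-dioxolan-2-yl}acetaldehyde | O=CCC1(OCCO1)C[C@@H](O[Si](C)(C)C(C)(C)C)C(C)=O | intermediate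
13 | (8S,9R)-9-[(tert-butyldimethylsilyl)oxy]-8-hydroxy-8-methyl-1,4-dioxaspiro[4.5]decan-7-one (C7 S, C8 R in target numbering) | C1C(=O)[C@@](C)(O)[C@H](O[Si](C)(C)C(C)(C)C)CC12OCCO2 | intermediate
14 | (4S,5R)-5-[(tert-butyldimethylsilyl)oxy]-4-hydroxy-4-methylcyclohexane-1,3-dione | O=C1CC(=O)[C@@](C)(O)[C@H](O[Si](C)(C)C(C)(C)C)C1 | intermediate
15 | tert-butyl(dimethyl){[(1R,6S)-6-methyl-3,5,6-tris[(trimethylsilyl)oxy]cyclohexa-2,4-dien-1-yl]oxy}silane | C[Si](C)(C)OC1=C[C@@H](O[Si](C)(C)C(C)(C)C)[C@](C)(O[Si](C)(C)C)C(O[Si](C)(C)C)=C1 | intermediate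
16 | (4S,5R)-5-[(tert-butyldimethylsilyl)oxy]-6-(dimethoxymethyl)-4-methyl-3,4-bis[(trimethylsilyl)oxy]cyclohex-2-en-1-one (C6 epimers) | COC(OC)C1C(=O)C=C(O[Si](C)(C)C)[C@@](C)(O[Si](C)(C)C)[C@@H]1O[Si](C)(C)C(C)(C)C | intermediate
17 | (4S,5R)-5-[(tert-butyldimethylsilyl)oxy]-6-(methoxymethylidene)-4-methyl-4-[(trimethylsilyl)oxy]cyclohexane-1,3-dione | COC=C1C(=O)CC(=O)[C@@](C)(O[Si](C)(C)C)[C@@H]1O[Si](C)(C)C(C)(C)C | intermediate
18 | (4S,5R)-5-[(tert-butyldimethylsilyl)oxy]-6-(methoxymethylidene)-4-methyl-3-oxo-4-[(trimethylsilyl)oxy]cyclohex-1-en-1-yl trifluoromethanesulfonate | COC=C1C(OS(=O)(=O)C(F)(F)F)=CC(=O)[C@@](C)(O[Si](C)(C)C)[C@@H]1O[Si](C)(C)C(C)(C)C | intermediate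
19 | (4S,5R)-5-[(tert-butyldimethylsilyl)oxy]-4-hydroxy-6-(hydroxymethylidene)-4-methyl-3-oxocyclohex-1-en-1-yl trifluoromethanesulfonate | OC=C1C(OS(=O)(=O)C(F)(F)F)=CC(=O)[C@@](C)(O)[C@@H]1O[Si](C)(C)C(C)(C)C | intermediate
20 | methyl (3S)-3-hydroxybutanoate | C[C@H](O)CC(=O)OC | starting material
21 | methyl (2S,3S)-3-hydroxy-2-methylbutanoate | COC(=O)[C@@H](C)[C@H](C)O | intermediate
22 | methyl (2S,3S)-3-[(tert-butyldimethylsilyl)oxy]-2-methylbutanoate | COC(=O)[C@@H](C)[C@H](C)O[Si](C)(C)C(C)(C)C | intermediate
23 | (2S,3S)-3-[(tert-butyldimethylsilyl)oxy]-2-methylbutanal | O=C[C@@H](C)[C@H](C)O[Si](C)(C)C(C)(C)C | intermediate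
24 | 2-(triphenylphosphoranylidene)propanal | CC(C=O)=P(c1ccccc1)(c1ccccc1)c1ccccc1 | starting material
25 | (2E,4R,5S)-5-[(tert-butyldimethylsilyl)oxy]-2,4-dimethylhex-2-enal | C/C(C=O)=C\[C@@H](C)[C@H](C)O[Si](C)(C)C(C)(C)C | intermediate
26 | ethyl 2-(triphenylphosphoranylidene)propanoate | CCOC(=O)C(C)=P(c1ccccc1)(c1ccccc1)c1ccccc1 | starting material
27 | ethyl (2E,4E,6R,7S)-7-[(tert-butyldimethylsilyl)oxy]-2,4,6-trimethylocta-2,4-dienoate | CCOC(=O)/C(C)=C/C(C)=C/[C@@H](C)[C@H](C)O[Si](C)(C)C(C)(C)C | intermediate
28 | (2E,4E,6R,7S)-7-[(tert-butyldimethylsilyl)oxy]-2,4,6-trimethylocta-2,4-dien-1-ol | OC/C(C)=C/C(C)=C/[C@@H](C)[C@H](C)O[Si](C)(C)C(C)(C)C | intermediate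
29 | {(2S,3S)-3-[(2E,4R,5S)-5-[(tert-butyldimethylsilyl)oxy]-4-methylhex-2-en-2-yl]-2-methyloxiran-2-yl}methanol | C/C(=C\[C@@H](C)[C@H](C)O[Si](C)(C)C(C)(C)C)[C@@H]1O[C@@]1(C)CO | intermediate
30 | (2R,3S)-3-[(2E,4R,5S)-5-[(tert-butyldimethylsilyl)oxy]-4-methylhex-2-en-2-yl]-2-methyloxirane-2-carbaldehyde | C/C(=C\[C@@H](C)[C@H](C)O[Si](C)(C)C(C)(C)C)[C@@H]1O[C@@]1(C)C=O | intermediate
31 | (2S,3S)-3-[(2E,4R,5S)-5-[(tert-butyldimethylsilyl)oxy]-4-methylhex-2-en-2-yl]-2-ethynyl-2-methyloxirane | C/C(=C\[C@@H](C)[C@H](C)O[Si](C)(C)C(C)(C)C)[C@@H]1O[C@@]1(C)C#C | intermediate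
32 | (5R,6S)-5-[(tert-butyldimethylsilyl)oxy]-3-({(2S,3S)-3-[(2E,4R,5S)-5-[(tert-butyldimethylsilyl)oxy]-4-methylhex-2-en-2-yl]-2-methyloxiran-2-yl}ethynyl)-6-hydroxy-4-(hydroxymethylidene)-6-methylcyclohex-2-en-1-one | OC=C1C(C#C[C@]2(C)O[C@H]2/C(C)=C/[C@@H](C)[C@H](C)O[Si](C)(C)C(C)(C)C)=CC(=O)[C@@](C)(O)[C@@H]1O[Si](C)(C)C(C)(C)C | intermediate
33 | (7S,8R)-8-[(tert-butyldimethylsilyl)oxy]-3-{(2R,3S)-3-[(2E,4R,5S)-5-[(tert-butyldimethylsilyl)oxy]-4-methylhex-2-en-2-yl]-2-methyloxiran-2-yl}-7-hydroxy-7-methyl-7,8-dihydro-6H-isochromen-6-one | C/C(=C\[C@@H](C)[C@H](C)O[Si](C)(C)C(C)(C)C)[C@@H]1O[C@@]1(C)C1=CC2=CC(=O)[C@@](C)(O)[C@H](O[Si](C)(C)C(C)(C)C)C2=CO1 | intermediate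
34 | Pestaphilone D, (7S,8R)-7,8-dihydroxy-3-{(2R,3S)-3-[(2E,4R,5S)-5-hydroxy-4-methylhex-2-en-2-yl]-2-methyloxiran-2-yl}-7-methyl-7,8-dihydro-6H-isochromen-6-one | C/C(=C\[C@@H](C)[C@H](C)O)[C@@H]1O[C@@]1(C)C1=CC2=CC(=O)[C@@](C)(O)[C@H](O)C2=CO1 | target

## Step count and risks

Total step count: 22. Longest linear sequence: 13 steps (steps 1–11, then 21 and 22) from (R)-malic acid. The alkyne branch is 9 steps (12–20) before the union.

Steps least certain to work:

Step 8 (key step). The most likely failures are poor facial selectivity at the ketone if catalyst and C8 centre are mismatched, and base-induced epimerisation at C8 or aldol closure competing with acyl-anion formation. Fallback from 12: a ketyl–carbonyl (pinacol) cyclisation with divalent samarium iodide (SmI2, THF, t-BuOH, −78 °C) forms the same C6–C7 bond without base. It should give the cis-6,7-diol with the tertiary hydroxyl anti to the C8 silyl ether, (7R,8R,9R)-9-[(tert-butyldimethylsilyl)oxy]-8-methyl-1,4-dioxaspiro[4.5]decane-7,8-diol F1. Oxidation of its secondary hydroxyl with Dess–Martin periodinane returns to 13.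

Step 10. The carbenium ion may attack C5 instead of C8a. The free silyl triflate needed to activate the orthoester may ionise the allylic C8 silyl ether of diene 15, followed by elimination, and the loss of methanol from 16 may be incomplete. Fallback from 14: diene 15 is freed from ammonium triflate by pentane trituration and treated with (chloromethylene)dimethyliminium chloride in CH2Cl2 at −40 °C, with no Lewis acid. Buffered work-up should give the enaminone (4S,5R)-5-[(tert-butyldimethylsilyl)oxy]-6-[(dimethylamino)methylidene]-4-methyl-4-[(trimethylsilyl)oxy]cyclohexane-1,3-dione F2. Sulfonylation with PhNTf2 and Et3N gives its C4a triflate, (4S,5R)-5-[(tert-butyldimethylsilyl)oxy]-6-[(dimethylamino)methylidene]-4-methyl-3-oxo-4-[(trimethylsilyl)oxy]cyclohex-1-en-1-yl trifluoromethanesulfonate F3. Aqueous HCl in THF hydrolyses the enaminone and the trimethylsilyl ether and returns to 19.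

Step 11. Sulfonylation may occur at the C6 oxygen, or on both oxygens unselectively, and the acid hydrolysis may also cleave the C8 silyl ether. Fallback from 17: the methoxy group is exchanged for an amine donor by addition–elimination with pyrrolidine (CH2Cl2, rt). This gives (4S,5R)-5-[(tert-butyldimethylsilyl)oxy]-4-methyl-6-[(pyrrolidin-1-yl)methylidene]-4-[(trimethylsilyl)oxy]cyclohexane-1,3-dione F4, in which the C4a oxygen is a vinylogous amide oxygen and by far the more nucleophilic. Sulfonylation gives (4S,5R)-5-[(tert-butyldimethylsilyl)oxy]-4-methyl-3-oxo-6-[(pyrrolidin-1-yl)methylidene]-4-[(trimethylsilyl)oxy]cyclohex-1-en-1-yl trifluoromethanesulfonate F5, and aqueous acid hydrolysis returns to 19.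

Step 21. Coupling may stall at the open enynone 32 without ring closure. Closure may go 5-exo, or the metals may open or rearrange the alkynyl epoxide. Fallback from 18, isolated before the acid treatment of step 11: plain Sonogashira coupling with 31 under the same Pd(PPh3)4/CuI conditions, with the C1 oxygen blocked, gives the methoxymethylene enynone (5R,6S)-5-[(tert-butyldimethylsilyl)oxy]-3-({(2S,3S)-3-[(2E,4R,5S)-5-[(tert-butyldimethylsilyl)oxy]-4-methylhex-2-en-2-yl]-2-methyloxiran-2-yl}ethynyl)-4-(methoxymethylidene)-6-methyl-6-[(trimethylsilyl)oxy]cyclohex-2-en-1-one F6. K2CO3 in aqueous methanol then cleaves the enol ether by addition–elimination at C1 and removes the trimethylsilyl ether. The liberated enolate is cyclised with catalytic silver carbonate Ag2CO3, which is basic rather than acidic, and the sequence returns to 33.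

Step 22. Fluoride or adventitious hydroxide may open the pyran at C1, acid may open the epoxide, or the hindered silyl ethers may cleave too slowly. Fallback: the silyl groups are removed before the union, when neither the pyran nor the epoxide–enol ether pair exists. From 31, TBAF in THF gives (2S,3R,4E)-5-[(2S,3S)-3-ethynyl-3-methyloxiran-2-yl]-3-methylhex-4-en-2-ol F7. From 19, HF·pyridine in MeCN gives (4S,5R)-4,5-dihydroxy-6-(hydroxymethylidene)-4-methyl-3-oxocyclohex-1-en-1-yl trifluoromethanesulfonate F8. Coupling and ring closure of F7 with F8 under the conditions of step 21 would then deliver 34 directly.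

Step 4. Over-addition to the tertiary alcohol is possible once the adduct collapses. Deprotonation of the ester could open the ketal, and the free α-hydroxy ketone could epimerise. Fallback from 8: i-PrMgCl and N,O-dimethylhydroxylamine hydrochloride (THF, −20 °C) open the dioxolanone to the Weinreb amide tert-butyl 2-{2-[(2R)-2-hydroxy-3-[methoxy(methyl)amino]-3-oxopropyl]-1,3-dioxolan-2-yl}acetate F9. Silylation with TBSCl and imidazole gives tert-butyl 2-{2-[(2R)-2-[(tert-butyldimethylsilyl)oxy]-3-[methoxy(methyl)amino]-3-oxopropyl]-1,3-dioxolan-2-yl}acetate F10. MeMgBr (THF, 0 °C) stops at the ketone and returns to 10.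

## Further compounds

F1 | step 8 | (7R,8R,9R)-9-[(tert-butyldimethylsilyl)oxy]-8-methyl-1,4-dioxaspiro[4.5]decane-7,8-diol | C1[C@@H](O)[C@@](C)(O)[C@H](O[Si](C)(C)C(C)(C)C)CC12OCCO2
F2 | step 10 | (4S,5R)-5-[(tert-butyldimethylsilyl)oxy]-6-[(dimethylamino)methylidene]-4-methyl-4-[(trimethylsilyl)oxy]cyclohexane-1,3-dione | CN(C)C=C1C(=O)CC(=O)[C@@](C)(O[Si](C)(C)C)[C@@H]1O[Si](C)(C)C(C)(C)C
F3 | step 10 | (4S,5R)-5-[(tert-butyldimethylsilyl)oxy]-6-[(dimethylamino)methylidene]-4-methyl-3-oxo-4-[(trimethylsilyl)oxy]cyclohex-1-en-1-yl trifluoromethanesulfonate | CN(C)C=C1C(OS(=O)(=O)C(F)(F)F)=CC(=O)[C@@](C)(O[Si](C)(C)C)[C@@H]1O[Si](C)(C)C(C)(C)C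
F4 | step 11 | (4S,5R)-5-[(tert-butyldimethylsilyl)oxy]-4-methyl-6-[(pyrrolidin-1-yl)methylidene]-4-[(trimethylsilyl)oxy]cyclohexane-1,3-dione | C1CCN(C1)C=C1C(=O)CC(=O)[C@@](C)(O[Si](C)(C)C)[C@@H]1O[Si](C)(C)C(C)(C)C
F5 | step 11 | (4S,5R)-5-[(tert-butyldimethylsilyl)oxy]-4-methyl-3-oxo-6-[(pyrrolidin-1-yl)methylidene]-4-[(trimethylsilyl)oxy]cyclohex-1-en-1-yl trifluoromethanesulfonate | C1CCN(C1)C=C1C(OS(=O)(=O)C(F)(F)F)=CC(=O)[C@@](C)(O[Si](C)(C)C)[C@@H]1O[Si](C)(C)C(C)(C)C
F6 | step 21 | (5R,6S)-5-[(tert-butyldimethylsilyl)oxy]-3-({(2S,3S)-3-[(2E,4R,5S)-5-[(tert-butyldimethylsilyl)oxy]-4-methylhex-2-en-2-yl]-2-methyloxiran-2-yl}ethynyl)-4-(methoxymethylidene)-6-methyl-6-[(trimethylsilyl)oxy]cyclohex-2-en-1-one | COC=C1C(C#C[C@]2(C)O[C@H]2/C(C)=C/[C@@H](C)[C@H](C)O[Si](C)(C)C(C)(C)C)=CC(=O)[C@@](C)(O[Si](C)(C)C)[C@@H]1O[Si](C)(C)C(C)(C)C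
F7 | step 22 | (2S,3R,4E)-5-[(2S,3S)-3-ethynyl-3-methyloxiran-2-yl]-3-methylhex-4-en-2-ol | C/C(=C\[C@@H](C)[C@H](C)O)[C@@H]1O[C@@]1(C)C#C
F8 | step 22 | (4S,5R)-4,5-dihydroxy-6-(hydroxymethylidene)-4-methyl-3-oxocyclohex-1-en-1-yl trifluoromethanesulfonate | OC=C1C(OS(=O)(=O)C(F)(F)F)=CC(=O)[C@@](C)(O)[C@@H]1O
F9 | step 4 | tert-butyl 2-{2-[(2R)-2-hydroxy-3-[methoxy(methyl)amino]-3-oxopropyl]-1,3-dioxolan-2-yl}acetate | CON(C)C(=O)[C@H](O)CC1(OCCO1)CC(=O)OC(C)(C)C
F10 | step 4 | tert-butyl 2-{2-[(2R)-2-[(tert-butyldimethylsilyl)oxy]-3-[methoxy(methyl)amino]-3-oxopropyl]-1,3-dioxolan-2-yl}acetate | CON(C)C(=O)[C@H](O[Si](C)(C)C(C)(C)C)CC1(OCCO1)CC(=O)OC(C)(C)C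
A1 | alternative 1 | 3-[3-(benzoyloxy)-1,4-dimethyl-5-[(triisopropylsilyl)oxy]-7-oxabicyclo[2.2.1]hept-5-ene-2-carbonyl]-1,3-oxazolidin-2-one (configuration as in the SMILES) | C[C@@]12O[C@@](C)(C=C1O[Si](C(C)C)(C(C)C)C(C)C)[C@@H](C(=O)N1CCOC1=O)[C@H]2OC(=O)c1ccccc1
A2 | alternative 1 | 2,5-dimethyl-3-[(triisopropylsilyl)oxy]furan | Cc1cc(O[Si](C(C)C)(C(C)C)C(C)C)c(C)o1
A3 | alternative 1 | 3-[(2Z)-3-(benzoyloxy)prop-2-enoyl]-1,3-oxazolidin-2-one | O=C(/C=C\OC(=O)c1ccccc1)N1CCOC1=O
A4 | alternative 2 | 7,8,14-tris(triethylsilyl) ether of Pestaphilone D | C/C(=C\[C@@H](C)[C@H](C)O[Si](CC)(CC)CC)[C@@H]1O[C@@]1(C)C1=CC2=CC(=O)[C@@](C)(O[Si](CC)(CC)CC)[C@H](O[Si](CC)(CC)CC)C2=CO1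
A5 | alternative 2 | (5R,6S)-4-(hydroxymethylidene)-6-methyl-5,6-bis[(triethylsilyl)oxy]cyclohex-2-en-1-one | OC=C1C=CC(=O)[C@@](C)(O[Si](CC)(CC)CC)[C@@H]1O[Si](CC)(CC)CC
A6 | alternative 2 | (2S,3S)-2-ethynyl-2-methyl-3-[(2E,4R,5S)-4-methyl-5-[(triethylsilyl)oxy]hex-2-en-2-yl]oxirane | C/C(=C\[C@@H](C)[C@H](C)O[Si](CC)(CC)CC)[C@@H]1O[C@@]1(C)C#C
A7 | alternative 3 | methyl 5-[(tert-butyldimethylsilyl)oxy]-6-hydroxy-2,5-dimethyl-4-oxocyclohex-2-ene-1-carboxylate (configuration as in the SMILES) | COC(=O)[C@H]1C(C)=CC(=O)[C@@](C)(O[Si](C)(C)C(C)(C)C)[C@@H]1O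
A8 | alternative 3 | methyl (3Z,6S)-6-[(tert-butyldimethylsilyl)oxy]-3,6-dimethyl-5,7-dioxohept-3-enoate | COC(=O)C/C(C)=C\C(=O)[C@@](C)(O[Si](C)(C)C(C)(C)C)C=O
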